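**Strategy.** Everything rests on cutting the bond between the quaternary ring-fusion carbon C3a (benzofuran numbering) and C1' of its angular prenyl group, which lies ortho to the C4 oxygen of the six-membered ring. A thermal [3,3] shift of a C4–O 2-methylbut-3-en-2-yl ether on the aromatic (2S)-2,3-dihydrobenzofuran makes this bond, sets C3a anti to the C2 hydroxyisopropyl group and turns the benzene ring into the cyclohexa-2,4-dienone in one operation; the prenyl group already on the para carbon C7 blocks rearomatisation. The precursor is the fully substituted arene with C5 isovaleryl, C6 methoxy, C7 prenyl and a free tertiary alcohol. Chloride-mediated O-demethylation then releases the enolised triketone.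

Key step: step 10

Assumption: the target is treated as the (2S,3aS) compound, with the C3a prenyl and the C2 hydroxyisopropyl group on opposite faces of the five-membered ring; the enolised triketone is drawn as its C6-enol/C4-ketone tautomer, which equilibrates with the other enol forms.

Design remark: the tertiary alcohol is carried unprotected and the C6 oxygen stays a methyl ether throughout; the methyl group comes with the starting material and is the only device that tells apart the two oxygens flanking C5.

**Step 1**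
Reactants: 1 5-methoxyresorcinol; 2 isovaleryl chloride
Product: 3 1-(2,4-dihydroxy-6-methoxyphenyl)-3-methylbutan-1-one
Conditions: AlCl3 (3 equiv), CH2Cl2–PhNO2, 0 °C → rt; then cold 1 M HCl
Reagents that add atoms: none
Why: Friedel–Crafts acylation of the phloroglucinol monomethyl ether, in which the two equivalent ring carbons ortho to the methoxy group and para to a hydroxyl should be acylated in preference to the single carbon between the hydroxyls, the low temperature sparing the ortho methoxy group from AlCl3 cleavage and the minor 2,6-dihydroxy-4-methoxy isomer being removed by chromatography.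

**Step 2**
Reactants: 3 1-(2,4-dihydroxy-6-methoxyphenyl)-3-methylbutan-1-one; 4 prenyl bromide
Product: 5 1-[2,4-dihydroxy-6-methoxy-3-(3-methylbut-2-en-1-yl)phenyl]-3-methylbutan-1-one
Conditions: KOH (10% aq., 2 equiv), 0 °C → rt; then 1 M HCl
Reagents that add atoms: none
Why: Base-mediated C-prenylation of an acylphloroglucinol phenoxide in water (C-allylation of an ambident phenoxide), expected to favour C3 between the two hydroxyls, with the C5 isomer and O-prenyl ethers separated by chromatography.

**Step 3**
Reactants: 5 1-[2,4-dihydroxy-6-methoxy-3-(3-methylbut-2-en-1-yl)phenyl]-3-methylbutan-1-one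
Product: 6 1-[2,4-bis(tert-butyldimethylsilyloxy)-6-methoxy-3-(3-methylbut-2-en-1-yl)phenyl]-3-methylbutan-1-one
Conditions: TBSOTf (2.4 equiv), 2,6-lutidine, CH2Cl2, −78 → 0 °C
Reagents that add atoms: tert-butyldimethylsilyl trifluoromethanesulfonate, CC(C)(C)[Si](C)(C)OS(=O)(=O)C(F)(F)F
Why: Silyl ether formation with the silyl triflate, which is reactive enough to cap also the hydrogen-bonded, doubly ortho-flanked hydroxyl, masks both oxidisable phenols before the dioxirane step.

**Step 4**
Reactants: 6 1-[2,4-bis(tert-butyldimethylsilyloxy)-6-methoxy-3-(3-methylbut-2-en-1-yl)phenyl]-3-methylbutan-1-one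
Product: 7 1-[2,4-bis(tert-butyldimethylsilyloxy)-3-{[(2R)-3,3-dimethyloxiran-2-yl]methyl}-6-methoxyphenyl]-3-methylbutan-1-one
Conditions: D-fructose-derived Shi ketone (0.3 equiv), KHSO5 (as 2KHSO5·KHSO4·K2SO4), K2CO3, Bu4NHSO4 (cat.), MeCN–CH2(OMe)2–aq. Na2B4O7/Na2EDTA buffer (pH ≈ 10.5), 0 °C
Reagents that add atoms: potassium peroxymonosulfate, [K+].[O-]S(=O)(=O)OO
Why: Shi asymmetric epoxidation, in which the chiral dioxirane from the D-fructose-derived ketone attacks the trisubstituted prenyl alkene through the spiro transition state on the face that gives the (R)-epoxide, while the ketone, the silyl ethers and the capped arene should be inert at 0 °C.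

**Step 5**
Reactants: 7 1-[2,4-bis(tert-butyldimethylsilyloxy)-3-{[(2R)-3,3-dimethyloxiran-2-yl]methyl}-6-methoxyphenyl]-3-methylbutan-1-one
Product: 10 1-[(2S)-4-hydroxy-2-(2-hydroxypropan-2-yl)-6-methoxy-2,3-dihydro-1-benzofuran-5-yl]-3-methylbutan-1-one, via mono-silyl epoxy phenol 8 (not isolated), via silyl dihydrobenzofuran 9 (not isolated)
Conditions: Bu4NF (1.05 equiv), THF, −20 → 0 °C; then Bu4NF (1.2 equiv), rt; AcOH quench
Reagents that add atoms: none
Why: Fluoride desilylation followed by base-mediated 5-exo-tet epoxide opening, in which the unhindered silyl ether para to the ketone is cleaved first and its phenoxide attacks the secondary epoxide carbon with inversion, so that (R) becomes (S) at C2, before the second portion of fluoride frees the hindered hydroxyl next to the ketone.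

**Step 6**
Reactants: 10 1-[(2S)-4-hydroxy-2-(2-hydroxypropan-2-yl)-6-methoxy-2,3-dihydro-1-benzofuran-5-yl]-3-methylbutan-1-one; 4 prenyl bromide
Product: 11 1-[(2S)-2-(2-hydroxypropan-2-yl)-6-methoxy-4-[(3-methylbut-2-en-1-yl)oxy]-2,3-dihydro-1-benzofuran-5-yl]-3-methylbutan-1-one
Conditions: K2CO3, DMF, rt
Reagents that add atoms: none
Why: Williamson etherification of the only phenol, whose hydroxyl is far more acidic than the tertiary alcohol, so that carbonate-mediated O-prenylation should occur at the C4 oxygen alone.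

**Step 7**
Reactants: 11 1-[(2S)-2-(2-hydroxypropan-2-yl)-6-methoxy-4-[(3-methylbut-2-en-1-yl)oxy]-2,3-dihydro-1-benzofuran-5-yl]-3-methylbutan-1-one
Product: 14 1-[(2S)-4-hydroxy-2-(2-hydroxypropan-2-yl)-6-methoxy-7-(3-methylbut-2-en-1-yl)-2,3-dihydro-1-benzofuran-5-yl]-3-methylbutan-1-one, via ortho-dienone 12 (not isolated), via para-dienone 13 (not isolated)
Conditions: Eu(fod)3 (10 mol%; fod = 6,6,7,7,8,8,8-heptafluoro-2,2-dimethyloctane-3,5-dionate), CHCl3, 70 °C, sealed tube
Reagents that add atoms: none
Why: Lewis-acid-accelerated para-Claisen–Cope sequence, in which the first [3,3] shift from the chelated C4 ether gives a blocked ortho-dienone, a Cope shift carries the allyl unit on to the free C7 as a normal prenyl group and enolisation restores the hydrogen-bonded phenol, C2 being untouched.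

**Step 8**
Reactants: 14 1-[(2S)-4-hydroxy-2-(2-hydroxypropan-2-yl)-6-methoxy-7-(3-methylbut-2-en-1-yl)-2,3-dihydro-1-benzofuran-5-yl]-3-methylbutan-1-one; 15 3-chloro-3-methylbut-1-yne
Product: 16 1-[(2S)-2-(2-hydroxypropan-2-yl)-6-methoxy-7-(3-methylbut-2-en-1-yl)-4-[(2-methylbut-3-yn-2-yl)oxy]-2,3-dihydro-1-benzofuran-5-yl]-3-methylbutan-1-one
Conditions: CuCl2·2H2O (1 mol%), DBU (1.5 equiv), MeCN, −5 → 0 °C
Reagents that add atoms: none
Why: Copper-catalysed propargylic substitution of a tertiary propargyl chloride by a phenoxide (through a copper acetylide that ionises to an allenylidene-type electrophile), the standard way to tertiary aryl propargyl ethers, which leaves the non-acidic tertiary alcohol alone.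

**Step 9**
Reactants: 16 1-[(2S)-2-(2-hydroxypropan-2-yl)-6-methoxy-7-(3-methylbut-2-en-1-yl)-4-[(2-methylbut-3-yn-2-yl)oxy]-2,3-dihydro-1-benzofuran-5-yl]-3-methylbutan-1-one
Product: 17 1-[(2S)-2-(2-hydroxypropan-2-yl)-6-methoxy-4-[(2-methylbut-3-en-2-yl)oxy]-7-(3-methylbut-2-en-1-yl)-2,3-dihydro-1-benzofuran-5-yl]-3-methylbutan-1-one
Conditions: H2 (1 atm), Pd/CaCO3 poisoned with Pb(OAc)2 (Lindlar catalyst), quinoline, EtOAc, 0 °C → rt; product used without delay
Reagents that add atoms: none
Why: Lindlar semi-hydrogenation of the terminal alkyne to the vinyl group, the quinoline-poisoned catalyst being expected to leave the trisubstituted prenyl alkenes and the aryl ketone unreduced.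

**Step 10**
Reactants: 17 1-[(2S)-2-(2-hydroxypropan-2-yl)-6-methoxy-4-[(2-methylbut-3-en-2-yl)oxy]-7-(3-methylbut-2-en-1-yl)-2,3-dihydro-1-benzofuran-5-yl]-3-methylbutan-1-one
Product: 18 (2S,3aS)-2-(2-hydroxypropan-2-yl)-6-methoxy-5-(3-methylbutanoyl)-3a,7-bis(3-methylbut-2-en-1-yl)-3,3a-dihydro-1-benzofuran-4(2H)-one
Conditions: degassed PhMe, 100–110 °C
Reagents that add atoms: none
Why: Concerted aromatic Claisen rearrangement: in a chair transition state the terminal CH2 of the O-bound 2-methylbut-3-en-2-yl group bonds to the ortho carbon C3a as the C4–O bond breaks, so the allyl unit arrives suprafacially as a normal prenyl group and C4 becomes the ring ketone. The closest known reaction type is the thermal rearrangement of ortho-blocked aryl 1,1-dimethylallyl ethers to 6,6-disubstituted cyclohexa-2,4-dienones. No ring is closed. The new C3a stereocentre is set by substrate control: the migrating chain sweeps over the face of the nearly planar bicycle that is not shielded by the C2 hydroxyisopropyl group (1,3 across the five-membered ring), which should give the 3aS, trans isomer. The step needs C3a to win over C5 and C7: the prenyl group on the para carbon C7 rules out relay and rearomatisation, while shifts to C5 or onward to C7 are reversible and give dienones that lack the conjugated acyl vinylogous ester, so 18 should accumulate as the thermodynamic sink. The tertiary ether should rearrange near 100 °C, a temperature the free tertiary alcohol and both prenyl alkenes tolerate.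

**Step 11**
Reactants: 18 (2S,3aS)-2-(2-hydroxypropan-2-yl)-6-methoxy-5-(3-methylbutanoyl)-3a,7-bis(3-methylbut-2-en-1-yl)-3,3a-dihydro-1-benzofuran-4(2H)-one
Product: 19 (2S,3aS)-6-hydroxy-2-(2-hydroxypropan-2-yl)-5-(3-methylbutanoyl)-3a,7-bis(3-methylbut-2-en-1-yl)-3,3a-dihydro-1-benzofuran-4(2H)-one
Conditions: LiCl (5 equiv), DMF, 120 °C; then cold 0.5 M HCl to pH 3
Reagents that add atoms: none
Why: Nucleophilic O-demethylation (SN2 attack of chloride on the methyl group) of the doubly activated vinylogous ester gives the lithium enolate of the β-triketone, which the mild acidification protonates, and neither stereocentre can epimerise because C3a is quaternary and C2 is not enolisable.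

**Compound list**
1 | 5-methoxyresorcinol | COc1cc(O)cc(O)c1 | starting material
2 | isovaleryl chloride (3-methylbutanoyl chloride) | CC(C)CC(Cl)=O | starting material
3 | 1-(2,4-dihydroxy-6-methoxyphenyl)-3-methylbutan-1-one | CC(C)CC(=O)c1c(O)cc(O)cc1OC | intermediate
4 | prenyl bromide (1-bromo-3-methylbut-2-ene) | CC(C)=CCBr | starting material
5 | 1-[2,4-dihydroxy-6-methoxy-3-(3-methylbut-2-en-1-yl)phenyl]-3-methylbutan-1-one | CC(C)CC(=O)c1c(O)c(CC=C(C)C)c(O)cc1OC | intermediate
6 | 1-[2,4-bis(tert-butyldimethylsilyloxy)-6-methoxy-3-(3-methylbut-2-en-1-yl)phenyl]-3-methylbutan-1-one | CC(C)CC(=O)c1c(O[Si](C)(C)C(C)(C)C)c(CC=C(C)C)c(O[Si](C)(C)C(C)(C)C)cc1OC | intermediate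
7 | 1-[2,4-bis(tert-butyldimethylsilyloxy)-3-{[(2R)-3,3-dimethyloxiran-2-yl]methyl}-6-methoxyphenyl]-3-methylbutan-1-one | CC(C)CC(=O)c1c(O[Si](C)(C)C(C)(C)C)c(C[C@H]2OC2(C)C)c(O[Si](C)(C)C(C)(C)C)cc1OC | intermediate
8 | 1-[2-(tert-butyldimethylsilyloxy)-3-{[(2R)-3,3-dimethyloxiran-2-yl]methyl}-4-hydroxy-6-methoxyphenyl]-3-methylbutan-1-one (present as its tetrabutylammonium phenoxide; not isolated) | CC(C)CC(=O)c1c(O[Si](C)(C)C(C)(C)C)c(C[C@H]2OC2(C)C)c(O)cc1OC | intermediate
9 | 1-[(2S)-4-(tert-butyldimethylsilyloxy)-2-(2-hydroxypropan-2-yl)-6-methoxy-2,3-dihydro-1-benzofuran-5-yl]-3-methylbutan-1-one (not isolated) | CC(C)CC(=O)c1c(OC)cc2O[C@H](C(C)(C)O)Cc2c1O[Si](C)(C)C(C)(C)C | intermediate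
10 | 1-[(2S)-4-hydroxy-2-(2-hydroxypropan-2-yl)-6-methoxy-2,3-dihydro-1-benzofuran-5-yl]-3-methylbutan-1-one | CC(C)CC(=O)c1c(OC)cc2O[C@H](C(C)(C)O)Cc2c1O | intermediate
11 | 1-[(2S)-2-(2-hydroxypropan-2-yl)-6-methoxy-4-[(3-methylbut-2-en-1-yl)oxy]-2,3-dihydro-1-benzofuran-5-yl]-3-methylbutan-1-one | CC(C)CC(=O)c1c(OC)cc2O[C@H](C(C)(C)O)Cc2c1OCC=C(C)C | intermediate
12 | (2S)-2-(2-hydroxypropan-2-yl)-6-methoxy-3a-(2-methylbut-3-en-2-yl)-5-(3-methylbutanoyl)-3,3a-dihydro-1-benzofuran-4(2H)-one (C3a configuration immaterial, centre erased in the next shift; not isolated) | CC(C)CC(=O)C1=C(OC)C=C2O[C@H](C(C)(C)O)CC2(C(C)(C)C=C)C1=O | intermediate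
13 | (2S)-2-(2-hydroxypropan-2-yl)-6-methoxy-5-(3-methylbutanoyl)-7-(3-methylbut-2-en-1-yl)-2,3-dihydro-1-benzofuran-4(7H)-one (C7 configuration immaterial, centre erased on enolisation; not isolated) | CC(C)CC(=O)C1=C(OC)C(CC=C(C)C)C2=C(C[C@@H](C(C)(C)O)O2)C1=O | intermediate
14 | 1-[(2S)-4-hydroxy-2-(2-hydroxypropan-2-yl)-6-methoxy-7-(3-methylbut-2-en-1-yl)-2,3-dihydro-1-benzofuran-5-yl]-3-methylbutan-1-one | CC(C)CC(=O)c1c(OC)c(CC=C(C)C)c2O[C@H](C(C)(C)O)Cc2c1O | intermediate
15 | 3-chloro-3-methylbut-1-yne | CC(C)(Cl)C#C | starting material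
16 | 1-[(2S)-2-(2-hydroxypropan-2-yl)-6-methoxy-7-(3-methylbut-2-en-1-yl)-4-[(2-methylbut-3-yn-2-yl)oxy]-2,3-dihydro-1-benzofuran-5-yl]-3-methylbutan-1-one | CC(C)CC(=O)c1c(OC)c(CC=C(C)C)c2O[C@H](C(C)(C)O)Cc2c1OC(C)(C)C#C | intermediate
17 | 1-[(2S)-2-(2-hydroxypropan-2-yl)-6-methoxy-4-[(2-methylbut-3-en-2-yl)oxy]-7-(3-methylbut-2-en-1-yl)-2,3-dihydro-1-benzofuran-5-yl]-3-methylbutan-1-one | CC(C)=CCc1c2O[C@H](C(C)(C)O)Cc2c(OC(C)(C)C=C)c(C(=O)CC(C)C)c1OC | intermediate
18 | (2S,3aS)-2-(2-hydroxypropan-2-yl)-6-methoxy-5-(3-methylbutanoyl)-3a,7-bis(3-methylbut-2-en-1-yl)-3,3a-dihydro-1-benzofuran-4(2H)-one | CC(C)=CCC1=C2O[C@H](C(C)(C)O)C[C@]2(CC=C(C)C)C(=O)C(C(=O)CC(C)C)=C1OC | intermediate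
19 | (2S,3aS)-6-hydroxy-2-(2-hydroxypropan-2-yl)-5-(3-methylbutanoyl)-3a,7-bis(3-methylbut-2-en-1-yl)-3,3a-dihydro-1-benzofuran-4(2H)-one | CC(C)=CCC1=C2O[C@H](C(C)(C)O)C[C@]2(CC=C(C)C)C(=O)C(C(=O)CC(C)C)=C1O | target

**Step count and risks**
Total step count: 11. Longest linear sequence: 11 steps (from 1).

Steps most likely to fail:

1. Step 10. The remote C2 group may discriminate the two faces of C3a only moderately, and the tertiary allyl ether may ionise or eliminate (loss of the C5 unit as isoprene, return of the phenol) faster than it rearranges. The fallback sets out from 14 and comes back at 18. Phenol 14 would be deprotonated with LiN(SiMe3)2 (1.0 equiv) in toluene–THF at 0 °C and C-alkylated with prenyl bromide 4. This is an alkylative dearomatisation of a lithium-chelated acylphloroglucinol-type phenoxide at the ortho carbon C3a, the same bond made intermolecularly, with the facial bias again supplied by the C2 substituent and tunable through counter-ion and solvent. No new compound is made on this path (F0).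

2. Step 8. The hydrogen-bonded, doubly ortho-flanked phenoxide may react too slowly, so that the tertiary propargyl electrophile is consumed by elimination to the enyne. The fallback sets out from 14 and comes back at 17, bypassing 16 and step 9. It is a Tsuji–Trost O-allylation with tert-butyl 2-methylbut-3-en-2-yl carbonate F1, prepared from 2-methylbut-3-en-2-ol with n-BuLi and Boc2O. With Pd(PPh3)4 (zerovalent palladium) in THF at 0 °C, the phenoxide should attack the more substituted terminus of the 1,1-dimethylallyl palladium complex under kinetic control and give the branched ether directly.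

3. Step 2. Alkylation may occur at the other free ring carbon (C5) or on oxygen, and a second prenyl group may be introduced, leaving little of the C3 isomer. The fallback sets out from 1 and comes back at 5, bypassing 3, and fixes the regiochemistry by directed ortho-metalation:
   - 1 is converted with MOMCl and iPr2NEt into 1-methoxy-3,5-bis(methoxymethoxy)benzene F2.
   - Lithiation with n-BuLi (THF, 0 °C) between the two MOM ethers, then CuBr·SMe2 and prenyl bromide 4, gives 5-methoxy-1,3-bis(methoxymethoxy)-2-(3-methylbut-2-en-1-yl)benzene F3.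
   - A second lithiation (n-BuLi, TMEDA) at one of the two equivalent remaining ring carbons, transmetalation with ZnCl2 and Negishi acylation with 2 under Pd(PPh3)4 catalysis gives 1-[6-methoxy-2,4-bis(methoxymethoxy)-3-(3-methylbut-2-en-1-yl)phenyl]-3-methylbutan-1-one F4.
   - HCl in MeOH at rt removes both MOM groups to give 5.

**Further compounds**
F0 | step 10 | none | none
F1 | step 8 | tert-butyl 2-methylbut-3-en-2-yl carbonate | CC(C)(C)OC(=O)OC(C)(C)C=C
F2 | step 2 | 1-methoxy-3,5-bis(methoxymethoxy)benzene | COCOc1cc(OC)cc(OCOC)c1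
F3 | step 2 | 5-methoxy-1,3-bis(methoxymethoxy)-2-(3-methylbut-2-en-1-yl)benzene | COCOc1cc(OC)cc(OCOC)c1CC=C(C)C
F4 | step 2 | 1-[6-methoxy-2,4-bis(methoxymethoxy)-3-(3-methylbut-2-en-1-yl)phenyl]-3-methylbutan-1-one | CC(C)CC(=O)c1c(OCOC)c(CC=C(C)C)c(OCOC)cc1OC
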